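**Plan**

- Numbering: lactone O1, C2(=O), C3, C4(OH), C5; chain C6–C14; ring A is the 3,4-disubstituted furan O1', C2'–C5' (C3' carries C14, C4' the CH2 to ring B, the terminal 3-furyl).
- Cuts: C9=C10 (Julia–Kocienski), C6–C7 (alkenyl–alkyl Negishi), C11=C12 (cross-metathesis), and in ring A the C3'–C4' bond plus one C–O bond.
- Enabling feature: C3' and C4' of ring A each lie α to a carbon (C2', C5') that was an aldehyde carbon, so the C3'–C4' bond links two enol carbons of like polarity. A silicon tether between the two enol oxygens allows their oxidative union, and the resulting 2,3-disubstituted succinaldehyde closes to ring A.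
- Forward: ring B is bought; ring A is made in step 5 and extended to an enal. The lactone ring is bought, opened to an enynoic acid and re-closed by iodolactonisation. The chain is joined at C6–C7, then at C9=C10, and O-demethylation ends the route.
- Stereochemistry: C7 (S) from (R)-butane-1,3-diol by SN2 iodination and a retentive Li/Zn/Pd sequence; 5E from anti iodolactonisation and retentive coupling; 9E from the Julia–Kocienski step; 11E from cross-metathesis.

Key step: step 5

Remark: enol ethers 2, 6 and 8–11 are E/Z mixtures and dialdehyde 12 is a diastereomer mixture; their SMILES carry no descriptors for these elements, which disappear when ring A becomes aromatic.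

**Route**

Step 1
Reactants: 1 hex-5-enal
Product: 2 (hexa-1,5-dien-1-yloxy)trimethylsilane
Conditions: Me3SiCl, Et3N, DMF, 80 °C
Reagents that add atoms: chlorotrimethylsilane, C[Si](C)(C)Cl
Why: Amine-mediated enol silylation of an aldehyde under equilibrating conditions gives the silyl enol ether, and the remote terminal alkene is untouched.

Step 2
Reactants: 3 3-bromofuran; 4 prop-2-en-1-ol (allyl alcohol)
Product: 5 3-(furan-3-yl)propanal
Conditions: Pd(OAc)2 (cat.), P(o-tol)3, Bu4NCl, NaHCO3, DMF, 90 °C
Reagents that add atoms: none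
Why: Heck reaction in which 3 adds oxidatively to zerovalent palladium, allyl alcohol inserts at its terminal carbon, and β-hydride elimination toward the carbinol gives an enol that tautomerises to the aldehyde.

Step 3
Reactants: 5 3-(furan-3-yl)propanal
Product: 6 {[3-(furan-3-yl)prop-1-en-1-yl]oxy}trimethylsilane
Conditions: Me3SiCl, Et3N, DMF, 80 °C
Reagents that add atoms: chlorotrimethylsilane, C[Si](C)(C)Cl
Why: The same enol silylation as in step 1, with only the α-CH2 of the aldehyde enolisable.

Step 4
Reactants: 2 (hexa-1,5-dien-1-yloxy)trimethylsilane; 6 {[3-(furan-3-yl)prop-1-en-1-yl]oxy}trimethylsilane; 7 dichlorodiisopropylsilane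
Product: 11 {[3-(furan-3-yl)prop-1-en-1-yl]oxy}(hexa-1,5-dien-1-yloxy)diisopropylsilane, via lithium hexa-1,5-dien-1-olate 8 (not isolated), via chloro(hexa-1,5-dien-1-yloxy)diisopropylsilane 9 (not isolated), via lithium 3-(furan-3-yl)prop-1-en-1-olate 10 (not isolated)
Conditions: 2, MeLi, THF, 0 °C to rt; added to 7 (1.05 equiv), THF, −78 °C; then 10 (from 6, MeLi, THF, 0 °C to rt), −78 °C to rt
Reagents that add atoms: none
Why: MeLi cleaves each trimethylsilyl enol ether to an amine-free lithium enolate, and the two isopropyl groups should let the first enolate displace only one chloride of 7 at −78 °C, so that the second enolate completes the unsymmetrical dialkoxysilane (sequential O-silylation of enolates).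

Step 5
Reactants: 11 {[3-(furan-3-yl)prop-1-en-1-yl]oxy}(hexa-1,5-dien-1-yloxy)diisopropylsilane
Product: 13 3-(but-3-en-1-yl)-4-(furan-3-ylmethyl)furan, via 2-(but-3-en-1-yl)-3-(furan-3-ylmethyl)butanedial 12 (not isolated)
Conditions: Ce(NH4)2(NO3)6 (2.2 equiv), NaHCO3, MeCN, −20 °C; work-up; then TsOH·H2O (cat.), toluene, 4 Å MS, 50 °C
Reagents that add atoms: none
Why: Proposed new method: one-electron oxidation of one enol ether of 11 by tetravalent cerium should give a radical cation that the second enol ether captures through a seven-membered 1,3-dioxa-2-silacycle, and a second oxidation with loss of the silicon group should release dialdehyde 12 with the C3'–C4' bond in place; the closest known reaction type is the Ce(NH4)2(NO3)6 coupling of unsymmetrical diisopropylsilyl bis-enol ethers of ketones to 1,4-diketones, which has not been shown for aldehyde-derived enol ethers. Ring A then closes by Paal–Knorr cyclodehydration, a 5-exo-trig attack of one formyl oxygen on the other protonated formyl carbon followed by loss of water. The two stereocentres formed at C3' and C4' are uncontrolled and are erased on aromatisation, so every diastereomer of 12 and every enol ether geometry of 11 should converge on 13. Cross-coupling over homodimerisation is secured by the tether, which makes the union intramolecular. Chemoselectivity is needed against ring B and the terminal alkene: the dialkoxysilyl enol ethers should be the most easily oxidised π-systems, the oxidation is run cold with NaHCO3 as buffer, and the butenyl chain offers an intermediate radical only 4-exo or 5-endo closures, which should not compete.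

Step 6
Reactants: 13 3-(but-3-en-1-yl)-4-(furan-3-ylmethyl)furan
Product: 14 (2E)-5-[4-(furan-3-ylmethyl)furan-3-yl]-2-methylpent-2-enal
Conditions: methacrolein (excess), second-generation Grubbs catalyst (H2IMes)(PCy3)Cl2Ru=CHPh (5 mol%), CH2Cl2, 40 °C
Reagents that add atoms: methacrolein, CC(=C)C=O
Why: Olefin cross-metathesis between the terminal alkene and the electron-poor 1,1-disubstituted alkene of methacrolein favours the cross product and sets C11=C12 as E (formyl trans to the chain), while the furans are inert to the ruthenium carbene.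

Step 7
Reactants: 15 4-hydroxy-3-methylfuran-2(5H)-one (3-methyltetronic acid)
Product: 16 4-methoxy-3-methylfuran-2(5H)-one
Conditions: Me2SO4, K2CO3, acetone, reflux
Reagents that add atoms: dimethyl sulfate, COS(=O)(=O)OC
Why: O-Alkylation of the vinylogous carboxylate with a hard electrophile should give the 4-methyl ether, C-alkylation being disfavoured at the methyl-bearing C3.

Step 8
Reactants: 16 4-methoxy-3-methylfuran-2(5H)-one
Product: 18 5-hydroxy-4-methoxy-3-methylfuran-2(5H)-one, via lithium 4-methoxy-3-methylfuran-2-olate 17 (not isolated)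
Conditions: LiN(iPr)2, THF, −78 °C; then 2-(phenylsulfonyl)-3-phenyloxaziridine, −78 °C; NH4Cl
Reagents that add atoms: 2-(phenylsulfonyl)-3-phenyloxaziridine, O=S(=O)(c1ccccc1)N1OC1c1ccccc1
Why: Deprotonation at C5, the γ-position of the vinylogous carbonate, gives furanolate 17, and electrophilic oxygen transfer from the N-sulfonyloxaziridine (enolate hydroxylation) at C5 should give the racemic lactol.

Step 9
Reactants: 18 5-hydroxy-4-methoxy-3-methylfuran-2(5H)-one
Product: 19 (2E)-3-methoxy-2-methylpent-2-en-4-ynoic acid
Conditions: dimethyl (1-diazo-2-oxopropyl)phosphonate, K2CO3 (3 equiv), MeOH, 0 °C to rt; then cold acid to pH 3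
Reagents that add atoms: dimethyl (1-diazo-2-oxopropyl)phosphonate, COP(=O)(OC)C(=[N+]=[N-])C(C)=O
Why: Ohira–Bestmann homologation, in which the lactol opens in basic methanol to the formyl acrylate and the formyl group becomes a terminal alkyne, with the cis relationship of carboxyl and alkyne inherited from the ring.

Step 10
Reactants: 19 (2E)-3-methoxy-2-methylpent-2-en-4-ynoic acid
Product: 20 (5E)-5-(iodomethylidene)-4-methoxy-3-methylfuran-2(5H)-one
Conditions: I2, NaHCO3, MeCN, rt, dark
Reagents that add atoms: iodine, [I][I]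
Why: Iodolactonisation by 5-exo-dig attack of the carboxylate on the iodonium-activated terminal alkyne at its internal carbon is an anti addition, so iodine should end trans to O1 and C5=C6 is set as E.

Step 11
Reactants: 21 (3R)-butane-1,3-diol
Product: 22 (2R)-4-[(tert-butyldimethylsilyl)oxy]butan-2-ol
Conditions: TBSCl, imidazole, CH2Cl2, 0 °C
Reagents that add atoms: tert-butylchlorodimethylsilane, CC(C)(C)[Si](C)(C)Cl
Why: Silylation of the primary hydroxyl is much faster than that of the secondary one (steric selection), and the stereocentre is not touched.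

Step 12
Reactants: 22 (2R)-4-[(tert-butyldimethylsilyl)oxy]butan-2-ol
Product: 23 tert-butyl{[(3S)-3-iodobutyl]oxy}dimethylsilane
Conditions: I2, PPh3, N-methylimidazole, CH2Cl2, −10 °C
Reagents that add atoms: iodine, [I][I]
Why: Appel-type iodination through an alkoxyphosphonium ion that iodide opens by SN2 with inversion turns the (R)-carbinol into the (S)-iodide, the low temperature limiting racemising iodide exchange.

Step 13
Reactants: 23 tert-butyl{[(3S)-3-iodobutyl]oxy}dimethylsilane; 20 (5E)-5-(iodomethylidene)-4-methoxy-3-methylfuran-2(5H)-one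
Product: 26 (5E)-5-{(2S)-4-[(tert-butyldimethylsilyl)oxy]-2-methylbutylidene}-4-methoxy-3-methylfuran-2(5H)-one, via {(2S)-4-[(tert-butyldimethylsilyl)oxy]butan-2-yl}lithium 24 (not isolated), via {(2S)-4-[(tert-butyldimethylsilyl)oxy]butan-2-yl}[(trimethylsilyl)methyl]zinc 25 (not isolated)
Conditions: tBuLi (2.2 equiv), pentane/Et2O, −100 °C (inverse addition); Me3SiCH2ZnBr·LiBr, THF, −100 to −30 °C; then 20, Pd2I2(PtBu3)2 (3 mol%), −25 °C
Reagents that add atoms: none
Why: Negishi coupling in which iodine–lithium exchange at −100 °C, transmetalation to zinc and the palladium-catalysed union of a secondary alkylzinc with an alkenyl iodide each proceed with retention, so C7 should become S and C5=C6 should stay E.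

Step 14
Reactants: 26 (5E)-5-{(2S)-4-[(tert-butyldimethylsilyl)oxy]-2-methylbutylidene}-4-methoxy-3-methylfuran-2(5H)-one
Product: 27 (5E)-5-[(2S)-4-hydroxy-2-methylbutylidene]-4-methoxy-3-methylfuran-2(5H)-one
Conditions: HF·pyridine, THF/pyridine, 0 °C to rt
Reagents that add atoms: none
Why: Fluoride-mediated desilylation under buffered conditions should free the primary alcohol without touching the enol lactone or its geometry.

Step 15
Reactants: 27 (5E)-5-[(2S)-4-hydroxy-2-methylbutylidene]-4-methoxy-3-methylfuran-2(5H)-one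
Product: 28 (5E)-4-methoxy-3-methyl-5-{(2S)-2-methyl-4-[(1-phenyl-1H-tetrazol-5-yl)sulfanyl]butylidene}furan-2(5H)-one
Conditions: 1-phenyl-1H-tetrazole-5-thiol, PPh3, DIAD, THF, 0 °C to rt
Reagents that add atoms: 1-phenyl-1H-tetrazole-5-thiol, Sc1nnnn1-c1ccccc1
Why: Mitsunobu thioetherification of the primary alcohol with the acidic heteroaryl thiol, with no stereocentre involved.

Step 16
Reactants: 28 (5E)-4-methoxy-3-methyl-5-{(2S)-2-methyl-4-[(1-phenyl-1H-tetrazol-5-yl)sulfanyl]butylidene}furan-2(5H)-one
Product: 29 (5E)-4-methoxy-3-methyl-5-{(2S)-2-methyl-4-[(1-phenyl-1H-tetrazol-5-yl)sulfonyl]butylidene}furan-2(5H)-one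
Conditions: (NH4)6Mo7O24·4H2O (cat.), 30% H2O2, EtOH, 0 °C to rt
Reagents that add atoms: hydrogen peroxide, OO
Why: Molybdate-catalysed peroxide oxidation of the sulfide to the sulfone, carried out before any furan is present and on an enol lactone alkene too electron-poor to be epoxidised.

Step 17
Reactants: 29 (5E)-4-methoxy-3-methyl-5-{(2S)-2-methyl-4-[(1-phenyl-1H-tetrazol-5-yl)sulfonyl]butylidene}furan-2(5H)-one; 14 (2E)-5-[4-(furan-3-ylmethyl)furan-3-yl]-2-methylpent-2-enal
Product: 31 (5E)-5-{(2S,4E,6E)-9-[4-(furan-3-ylmethyl)furan-3-yl]-2,6-dimethylnona-4,6-dien-1-ylidene}-4-methoxy-3-methylfuran-2(5H)-one, via C9-potassio sulfone 30 (not isolated)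
Conditions: KN(SiMe3)2 added to 29 and 14, DME, −60 °C to rt
Reagents that add atoms: none
Why: Julia–Kocienski olefination in which carbanion 30 adds to the conjugated aldehyde and Smiles rearrangement with loss of SO2 and the tetrazolone should give C9=C10 as E, adducts of conjugated aldehydes being able to equilibrate before elimination, while adding the base last keeps 30 short-lived and the in-plane C7–H (A(1,3) strain) resists deprotonation.

Step 18
Reactants: 31 (5E)-5-{(2S,4E,6E)-9-[4-(furan-3-ylmethyl)furan-3-yl]-2,6-dimethylnona-4,6-dien-1-ylidene}-4-methoxy-3-methylfuran-2(5H)-one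
Product: 32 (5E)-5-{(2S,4E,6E)-9-[4-(furan-3-ylmethyl)furan-3-yl]-2,6-dimethylnona-4,6-dien-1-ylidene}-4-hydroxy-3-methylfuran-2(5H)-one (CNP0017516.1)
Conditions: LiSCH2CH2CH3, HMPA, rt; then cold dilute HCl to pH 3
Reagents that add atoms: none
Why: SN2 demethylation of the vinylogous methyl carbonate by the soft thiolate should free the tetronic acid without heat or strong acid, sparing the furans, the diene and the E geometry at C5=C6.

**Compound list**

1 | hex-5-enal | C=CCCCC=O | starting material
2 | (hexa-1,5-dien-1-yloxy)trimethylsilane (E/Z mixture) | C=CCCC=CO[Si](C)(C)C | intermediate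
3 | 3-bromofuran | Brc1ccoc1 | starting material
4 | prop-2-en-1-ol (allyl alcohol) | C=CCO | starting material
5 | 3-(furan-3-yl)propanal | O=CCCc1ccoc1 | intermediate
6 | {[3-(furan-3-yl)prop-1-en-1-yl]oxy}trimethylsilane (E/Z mixture) | C[Si](C)(C)OC=CCc1ccoc1 | intermediate
7 | dichlorodiisopropylsilane | CC(C)[Si](Cl)(Cl)C(C)C | starting material
8 | lithium hexa-1,5-dien-1-olate | [Li+].[O-]C=CCCC=C | intermediate
9 | chloro(hexa-1,5-dien-1-yloxy)diisopropylsilane | CC(C)[Si](Cl)(OC=CCCC=C)C(C)C | intermediate
10 | lithium 3-(furan-3-yl)prop-1-en-1-olate | [Li+].[O-]C=CCc1ccoc1 | intermediate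
11 | {[3-(furan-3-yl)prop-1-en-1-yl]oxy}(hexa-1,5-dien-1-yloxy)diisopropylsilane | CC(C)[Si](OC=CCCC=C)(OC=CCc1ccoc1)C(C)C | intermediate
12 | 2-(but-3-en-1-yl)-3-(furan-3-ylmethyl)butanedial (diastereomer mixture) | O=CC(CCC=C)C(Cc1ccoc1)C=O | intermediate
13 | 3-(but-3-en-1-yl)-4-(furan-3-ylmethyl)furan | C=CCCc1cocc1Cc1ccoc1 | intermediate
14 | (2E)-5-[4-(furan-3-ylmethyl)furan-3-yl]-2-methylpent-2-enal | O=C/C(C)=C/CCc1cocc1Cc1ccoc1 | intermediate
15 | 4-hydroxy-3-methylfuran-2(5H)-one (3-methyltetronic acid) | CC1=C(O)COC1=O | starting material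
16 | 4-methoxy-3-methylfuran-2(5H)-one | CC1=C(OC)COC1=O | intermediate
17 | lithium 4-methoxy-3-methylfuran-2-olate | [Li+].[O-]c1occ(OC)c1C | intermediate
18 | 5-hydroxy-4-methoxy-3-methylfuran-2(5H)-one (racemic lactol) | CC1=C(OC)C(O)OC1=O | intermediate
19 | (2E)-3-methoxy-2-methylpent-2-en-4-ynoic acid (carboxyl cis to the alkyne) | C#C/C(OC)=C(/C)C(=O)O | intermediate
20 | (5E)-5-(iodomethylidene)-4-methoxy-3-methylfuran-2(5H)-one | CC1=C(OC)/C(=C\I)OC1=O | intermediate
21 | (3R)-butane-1,3-diol | C[C@@H](O)CCO | starting material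
22 | (2R)-4-[(tert-butyldimethylsilyl)oxy]butan-2-ol | C[C@@H](O)CCO[Si](C)(C)C(C)(C)C | intermediate
23 | tert-butyl{[(3S)-3-iodobutyl]oxy}dimethylsilane | C[C@H](I)CCO[Si](C)(C)C(C)(C)C | intermediate
24 | {(2S)-4-[(tert-butyldimethylsilyl)oxy]butan-2-yl}lithium | C[C@H]([Li])CCO[Si](C)(C)C(C)(C)C | intermediate
25 | {(2S)-4-[(tert-butyldimethylsilyl)oxy]butan-2-yl}[(trimethylsilyl)methyl]zinc | C[C@H]([Zn]C[Si](C)(C)C)CCO[Si](C)(C)C(C)(C)C | intermediate
26 | (5E)-5-{(2S)-4-[(tert-butyldimethylsilyl)oxy]-2-methylbutylidene}-4-methoxy-3-methylfuran-2(5H)-one | CC1=C(OC)/C(=C\[C@@H](C)CCO[Si](C)(C)C(C)(C)C)OC1=O | intermediate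
27 | (5E)-5-[(2S)-4-hydroxy-2-methylbutylidene]-4-methoxy-3-methylfuran-2(5H)-one | CC1=C(OC)/C(=C\[C@@H](C)CCO)OC1=O | intermediate
28 | (5E)-4-methoxy-3-methyl-5-{(2S)-2-methyl-4-[(1-phenyl-1H-tetrazol-5-yl)sulfanyl]butylidene}furan-2(5H)-one | CC1=C(OC)/C(=C\[C@@H](C)CCSc2nnnn2-c2ccccc2)OC1=O | intermediate
29 | (5E)-4-methoxy-3-methyl-5-{(2S)-2-methyl-4-[(1-phenyl-1H-tetrazol-5-yl)sulfonyl]butylidene}furan-2(5H)-one | CC1=C(OC)/C(=C\[C@@H](C)CCS(=O)(=O)c2nnnn2-c2ccccc2)OC1=O | intermediate
30 | potassium salt of 29 deprotonated at C9 (α to sulfur) | [K+].CC1=C(OC)/C(=C\[C@@H](C)C[CH-]S(=O)(=O)c2nnnn2-c2ccccc2)OC1=O | intermediate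
31 | (5E)-5-{(2S,4E,6E)-9-[4-(furan-3-ylmethyl)furan-3-yl]-2,6-dimethylnona-4,6-dien-1-ylidene}-4-methoxy-3-methylfuran-2(5H)-one | CC1=C(OC)/C(=C\[C@@H](C)C/C=C/C(C)=C/CCc2cocc2Cc2ccoc2)OC1=O | intermediate
32 | (5E)-5-{(2S,4E,6E)-9-[4-(furan-3-ylmethyl)furan-3-yl]-2,6-dimethylnona-4,6-dien-1-ylidene}-4-hydroxy-3-methylfuran-2(5H)-one | CC1=C(O)/C(=C\[C@@H](C)C/C=C/C(C)=C/CCc2cocc2Cc2ccoc2)OC1=O | target

**Step count and risks**

Total step count: 18. Longest linear sequence: 10 steps (7, 8, 9, 10, 13, 14, 15, 16, 17, 18).

Steps most likely to fail: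

1. Step 5, the step that carries the label for a new method. Tetravalent cerium may over-oxidise ring B, the enol ethers may hydrolyse before they couple, or the radical cation may be intercepted by nitrate before ring closure. The fallback uses known chemistry, sets out from aldehyde 5 and comes back at dialdehyde 12. Nitromethane is added to pent-4-enal (Henry reaction) to give 1-nitrohex-5-en-2-ol F1, which is dehydrated (dicyclohexylcarbodiimide, CuCl) to (1E)-1-nitrohexa-1,5-diene F2. Amine-catalysed Michael addition of 5 (pyrrolidine or a diarylprolinol silyl ether) to F2 gives 2-(furan-3-ylmethyl)-3-(nitromethyl)hept-6-enal F3. A Nef reaction (NaOMe, MeOH; then cold H2SO4) converts the nitromethyl group into the second formyl group, and 12 is cyclodehydrated to 13 as in step 5.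

2. Step 13. The secondary alkyl metal may lose configuration during exchange or transmetalation, or the alkylpalladium intermediate may undergo β-hydride elimination and re-insertion to the linear isomer. The fallback forms C5=C6 by aldol condensation; it sets out from tetronate 16 and comes back at silyl ether 26. Commercial (S)-2-methylbutane-1,4-diol is silylated at the less hindered C4 hydroxyl (TBSCl, imidazole, −20 °C) to (2S)-4-[(tert-butyldimethylsilyl)oxy]-2-methylbutan-1-ol F4 and oxidised with Dess–Martin periodinane to (2S)-4-[(tert-butyldimethylsilyl)oxy]-2-methylbutanal F5. Dienolate 17, made from 16 as in step 8, adds to F5 at −78 °C to give 5-{(2S)-4-[(tert-butyldimethylsilyl)oxy]-1-hydroxy-2-methylbutyl}-4-methoxy-3-methylfuran-2(5H)-one F6. This is converted (MsCl, Et3N) into its methanesulfonate F7 and eliminated with DBU. The E isomer 26 is separated by chromatography, and the Z isomer is re-equilibrated photochemically and recycled. C7 then comes from the chiral pool and no configurationally labile organometallic is needed, at the price of lower geometric selectivity.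

3. Step 9. The lactol may open too slowly for the homologation to keep pace with decomposition of the diazophosphonate, or methoxide may add to the intermediate diazoalkene. The fallback sets out from lactol 18 and comes back at acid 19 in two classical operations. A Wittig reaction with Ph3P=CHCl (from (chloromethyl)triphenylphosphonium chloride and KOtBu, in excess to allow for the acidic proton) gives (2E)-5-chloro-3-methoxy-2-methylpenta-2,4-dienoic acid F8 as a 4E/4Z mixture. Dehydrochlorination with LiN(iPr)2 (3 equiv, THF, −78 °C) then returns 19 after acidification.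

Further compounds
F1 | step 5 | 1-nitrohex-5-en-2-ol | C=CCCC(O)C[N+](=O)[O-]
F2 | step 5 | (1E)-1-nitrohexa-1,5-diene | C=CCC/C=C/[N+](=O)[O-]
F3 | step 5 | 2-(furan-3-ylmethyl)-3-(nitromethyl)hept-6-enal (diastereomer mixture) | O=CC(Cc1ccoc1)C(CCC=C)C[N+](=O)[O-]
F4 | step 13 | (2S)-4-[(tert-butyldimethylsilyl)oxy]-2-methylbutan-1-ol | OC[C@@H](C)CCO[Si](C)(C)C(C)(C)C
F5 | step 13 | (2S)-4-[(tert-butyldimethylsilyl)oxy]-2-methylbutanal | O=C[C@@H](C)CCO[Si](C)(C)C(C)(C)C
F6 | step 13 | 5-{(2S)-4-[(tert-butyldimethylsilyl)oxy]-1-hydroxy-2-methylbutyl}-4-methoxy-3-methylfuran-2(5H)-one (mixture at C5 and the carbinol carbon) | CC1=C(OC)C(OC1=O)C(O)[C@@H](C)CCO[Si](C)(C)C(C)(C)C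
F7 | step 13 | (2S)-4-[(tert-butyldimethylsilyl)oxy]-1-(3-methoxy-4-methyl-5-oxo-2,5-dihydrofuran-2-yl)-2-methylbutyl methanesulfonate | CC1=C(OC)C(OC1=O)C(OS(C)(=O)=O)[C@@H](C)CCO[Si](C)(C)C(C)(C)C
F8 | step 9 | (2E)-5-chloro-3-methoxy-2-methylpenta-2,4-dienoic acid (4E/4Z mixture) | ClC=C/C(OC)=C(/C)C(=O)O
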